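**Retrosynthetic overview**
1. Target 13 ⇐ hydrogenolysis of the 2′-O-benzyl ether 12.
2. 12 ⇐ C6–O bond made last by a new direct ortho-C–H hydroxylation of 5-hydroxyflavone 9 (phenolate + N-sulfonyloxaziridine).
3. 9 ⇐ chelation-controlled 5-O-demethylation of 5,7,8-trimethoxyflavone 8.
4. 8 ⇐ pyranone closure by oxidative cyclisation of 2′-hydroxychalcone 6 ⇐ Claisen–Schmidt union of acetophenone 3 (A ring) and aldehyde 5 (B ring).
5. Ring order: the A and B rings are bought (1, 4); the only ring formed is the pyranone C ring (step 4).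

Assumption: the target has no stereocentre and no configurationally stable axis (the C2–C1′ bond rotates freely), so "single enantiomer" is read as the achiral compound drawn; the only stereo-elements in the route are the E-alkene of 6 and transient racemic centres in 7 and 11.

**Route**

Step 1
Reactants: 1 1,2,3,5-tetramethoxybenzene
Product: 3 1-(2-hydroxy-3,4,6-trimethoxyphenyl)ethanone, via tetramethoxyacetophenone 2 (not isolated)
Conditions: AcCl (1.2 equiv), AlCl3 (2.5 equiv), CH2Cl2, 0 °C → rt; ice/aq. HCl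
Reagents that add atoms: acetyl chloride, CC(=O)Cl
Why: Friedel–Crafts acylation at one of the two equivalent free positions gives 2, and AlCl3 then cleaves the more crowded carbonyl-flanking 2-OMe (buttressed by the 3-OMe) through an aluminium chelate (ortho-selective Lewis-acid demethylation) to give the hydrogen-bonded phenol 3.

Step 2
Reactants: 4 2-hydroxy-6-methoxybenzaldehyde
Product: 5 2-(benzyloxy)-6-methoxybenzaldehyde
Conditions: BnBr, K2CO3, DMF, 60 °C
Reagents that add atoms: benzyl bromide, BrCc1ccccc1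
Why: Williamson ether synthesis on the phenoxide is straightforward and the aldehyde is untouched.

Step 3
Reactants: 3 1-(2-hydroxy-3,4,6-trimethoxyphenyl)ethanone; 5 2-(benzyloxy)-6-methoxybenzaldehyde
Product: 6 (E)-3-[2-(benzyloxy)-6-methoxyphenyl]-1-(2-hydroxy-3,4,6-trimethoxyphenyl)prop-2-en-1-one
Conditions: KOH (50% aq.), EtOH, rt, 48 h; acidify to pH 3
Reagents that add atoms: none
Why: Claisen–Schmidt aldol condensation of the methyl ketone enolate with a non-enolisable aldehyde, with E1cB dehydration giving the thermodynamic E-enone.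

Step 4
Reactants: 6 (E)-3-[2-(benzyloxy)-6-methoxyphenyl]-1-(2-hydroxy-3,4,6-trimethoxyphenyl)prop-2-en-1-one
Product: 8 2-[2-(benzyloxy)-6-methoxyphenyl]-5,7,8-trimethoxy-4H-chromen-4-one, via flavanone 7 (not isolated)
Conditions: I2 (10 mol %), DMSO, 130 °C, 2 h
Reagents that add atoms: none
Why: I2/DMSO oxidative cyclisation: 6-endo oxa-Michael closure to flavanone 7, then iodine-mediated α,β-dehydrogenation with DMSO as terminal oxidant, which removes the racemic C2 centre of 7.

Step 5
Reactants: 8 2-[2-(benzyloxy)-6-methoxyphenyl]-5,7,8-trimethoxy-4H-chromen-4-one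
Product: 9 2-[2-(benzyloxy)-6-methoxyphenyl]-5-hydroxy-7,8-dimethoxy-4H-chromen-4-one
Conditions: AlCl3 (3 equiv), MeCN, 0 °C → rt; then 1 M HCl
Reagents that add atoms: none
Why: Chelation-controlled Lewis-acid demethylation: aluminium bridges C4=O and the peri 5-OMe in a six-membered chelate, so chloride cleaves only that methyl while the 7-, 8- and 6′-methyl ethers and the benzyl ether in the nitrile-moderated medium are left.

Step 6
Reactants: 9 2-[2-(benzyloxy)-6-methoxyphenyl]-5-hydroxy-7,8-dimethoxy-4H-chromen-4-one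
Product: 12 2-[2-(benzyloxy)-6-methoxyphenyl]-5,6-dihydroxy-7,8-dimethoxy-4H-chromen-4-one, via potassium 5-phenolate 10 (not isolated), via C6-hydroxy dienone alkoxide 11 (not isolated)
Conditions: KHMDS (1.0 equiv), 18-crown-6 (1.0 equiv), THF, −78 °C; inverse addition to 3-phenyl-2-(phenylsulfonyl)oxaziridine (1.1 equiv), THF, −78 → −20 °C, Ar; 1 M HCl quench
Reagents that add atoms: 3-phenyl-2-(phenylsulfonyl)oxaziridine, O=S(=O)(c1ccccc1)N1OC1c1ccccc1 (delivers the C6 oxygen); KHMDS, C[Si](C)(C)[N-][Si](C)(C)C.[K+] (supplies only the K+ of 10 and 11)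
Why: Proposed new method: direct ortho-C–H hydroxylation of a chelated 5-hydroxyflavone through its crown-ether-separated potassium phenolate 10, whose C6 (the only unsubstituted ortho/para carbon, C4a and C8 being blocked and the neutral B-ring diether and electron-poor C2=C3 being too weakly nucleophilic) attacks the electrophilic oxaziridine oxygen in an SN2-type O-transfer, the hemiaminal collapses to sulfonimine plus dienone alkoxide 11, and 11 rearomatises by C6–H tautomerisation (erasing its racemic centre) to the catechol monoanion that is protonated on quench; the closest known reaction types are the Davis oxaziridine α-hydroxylation of enolates and oxaziridine hydroxylative dearomatisation of naphtholates (and the Elbs persulfate logic of phenolate plus electrophilic oxygen), which to my knowledge have not been applied to a flavone phenolate.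

Step 7
Reactants: 12 2-[2-(benzyloxy)-6-methoxyphenyl]-5,6-dihydroxy-7,8-dimethoxy-4H-chromen-4-one
Product: 13 5,6-dihydroxy-2-(2-hydroxy-6-methoxyphenyl)-7,8-dimethoxy-4H-chromen-4-one (5,6,2′-trihydroxy-7,8,6′-trimethoxyflavone)
Conditions: H2 (1 atm), 10% Pd/C, EtOAc/MeOH, rt; work-up under Ar
Reagents that add atoms: none
Why: Pd-catalysed hydrogenolysis cleaves the benzyl aryl ether while methyl ethers and the flavone C2=C3 bond are inert at 1 atm and rt, and no stereocentre is present in the product.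

**Compound list**
1 | 1,2,3,5-tetramethoxybenzene | COc1cc(OC)c(OC)c(OC)c1 | starting material
2 | 1-(2,3,4,6-tetramethoxyphenyl)ethanone | CC(=O)c1c(OC)cc(OC)c(OC)c1OC | intermediate (not isolated)
3 | 1-(2-hydroxy-3,4,6-trimethoxyphenyl)ethanone | CC(=O)c1c(OC)cc(OC)c(OC)c1O | intermediate
4 | 2-hydroxy-6-methoxybenzaldehyde | COc1cccc(O)c1C=O | starting material
5 | 2-(benzyloxy)-6-methoxybenzaldehyde | COc1cccc(OCc2ccccc2)c1C=O | intermediate
6 | (E)-3-[2-(benzyloxy)-6-methoxyphenyl]-1-(2-hydroxy-3,4,6-trimethoxyphenyl)prop-2-en-1-one | COc1cccc(OCc2ccccc2)c1/C=C/C(=O)c1c(OC)cc(OC)c(OC)c1O | intermediate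
7 | rac-2-[2-(benzyloxy)-6-methoxyphenyl]-5,7,8-trimethoxychroman-4-one (flavanone) | COc1cccc(OCc2ccccc2)c1C1CC(=O)c2c(OC)cc(OC)c(OC)c2O1 | intermediate (not isolated)
8 | 2-[2-(benzyloxy)-6-methoxyphenyl]-5,7,8-trimethoxy-4H-chromen-4-one | COc1cccc(OCc2ccccc2)c1-c1cc(=O)c2c(OC)cc(OC)c(OC)c2o1 | intermediate
9 | 2-[2-(benzyloxy)-6-methoxyphenyl]-5-hydroxy-7,8-dimethoxy-4H-chromen-4-one | COc1cccc(OCc2ccccc2)c1-c1cc(=O)c2c(O)cc(OC)c(OC)c2o1 | intermediate
10 | potassium 5-phenolate of 9 | COc1cccc(OCc2ccccc2)c1-c1cc(=O)c2c([O-])cc(OC)c(OC)c2o1.[K+] | intermediate (not isolated)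
11 | potassium alkoxide of rac-2-[2-(benzyloxy)-6-methoxyphenyl]-6-hydroxy-7,8-dimethoxy-6H-chromene-4,5-dione (racemic at C6, transient) | COc1cccc(OCc2ccccc2)c1C1=CC(=O)C2=C(O1)C(OC)=C(OC)C([O-])C2=O.[K+] | intermediate (not isolated)
12 | 2-[2-(benzyloxy)-6-methoxyphenyl]-5,6-dihydroxy-7,8-dimethoxy-4H-chromen-4-one | COc1cccc(OCc2ccccc2)c1-c1cc(=O)c2c(O)c(O)c(OC)c(OC)c2o1 | intermediate
13 | 5,6-dihydroxy-2-(2-hydroxy-6-methoxyphenyl)-7,8-dimethoxy-4H-chromen-4-one (achiral) | COc1cccc(O)c1-c1cc(=O)c2c(O)c(O)c(OC)c(OC)c2o1 | target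

**Totals and risks**

Total step count: 7. Longest linear sequence: 6 steps (1 → 3 → 6 → 8 → 9 → 12 → 13; the arm 4 → 5 → 6 is equally long).

Step 6 (the proposed new hydroxylation) is the most likely to fail. The chelated phenolate may be too weakly C-nucleophilic, oxygen may go to C8 ipso to the methoxy group (leading to a 5,8-quinone), or the catecholate may over-oxidise. The fallback uses known chemistry, sets out from 9 and comes back at 12. Duff formylation (hexamethylenetetramine, AcOH, 100 °C; aq. HCl) at the only free position ortho to the 5-OH gives 2-[2-(benzyloxy)-6-methoxyphenyl]-5-hydroxy-7,8-dimethoxy-4-oxo-4H-chromene-6-carbaldehyde F1. Dakin oxidation (30% H2O2, aq. NaOH, THF, 0 °C, Ar) then passes through 2-[2-(benzyloxy)-6-methoxyphenyl]-5-hydroxy-7,8-dimethoxy-4-oxo-4H-chromen-6-yl formate F2, which is hydrolysed in the same pot to 12.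

Step 5 is the second risk: AlCl3 may partly cleave the benzyl ether along with the 5-O-methyl. The fallback changes the protecting-group logic, sets out from 8 and comes back at 9. Excess BCl3 (CH2Cl2, −78 → 0 °C) deliberately removes both the chelated 5-O-methyl and the benzyl group to give 5-hydroxy-2-(2-hydroxy-6-methoxyphenyl)-7,8-dimethoxy-4H-chromen-4-one (rivularin) F3. The non-chelated 2′-OH alone is then re-benzylated (BnBr 1.05 equiv, K2CO3, acetone, rt), the hydrogen-bonded 5-OH being far less nucleophilic, which returns 9.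

Step 3 is the third risk: both partners are doubly ortho-substituted, so the condensation may stall or give chalcone/flavanone mixtures. The fallback replaces the chalcone route by a 1,3-diketone route, sets out from 5 and 3 and comes back at 8, bypassing 6. Pinnick oxidation of 5 (NaClO2, NaH2PO4, 2-methyl-2-butene, t-BuOH/H2O) gives 2-(benzyloxy)-6-methoxybenzoic acid F4. Oxalyl chloride with catalytic DMF (CH2Cl2, rt) gives 2-(benzyloxy)-6-methoxybenzoyl chloride F5. C-aroylation of the lithium dianion of 3 (LiHMDS 3.2 equiv, THF, −78 °C → rt; Baker–Venkataraman-type Claisen condensation) gives 1-[2-(benzyloxy)-6-methoxyphenyl]-3-(2-hydroxy-3,4,6-trimethoxyphenyl)propane-1,3-dione F6. Acid cyclodehydration (cat. H2SO4, AcOH, 60 °C) closes the pyranone to 8.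

**Further compounds**
F1 | step 6 | 2-[2-(benzyloxy)-6-methoxyphenyl]-5-hydroxy-7,8-dimethoxy-4-oxo-4H-chromene-6-carbaldehyde | COc1cccc(OCc2ccccc2)c1-c1cc(=O)c2c(O)c(C=O)c(OC)c(OC)c2o1
F2 | step 6 | 2-[2-(benzyloxy)-6-methoxyphenyl]-5-hydroxy-7,8-dimethoxy-4-oxo-4H-chromen-6-yl formate | COc1cccc(OCc2ccccc2)c1-c1cc(=O)c2c(O)c(OC=O)c(OC)c(OC)c2o1
F3 | step 5 | 5-hydroxy-2-(2-hydroxy-6-methoxyphenyl)-7,8-dimethoxy-4H-chromen-4-one (rivularin) | COc1cccc(O)c1-c1cc(=O)c2c(O)cc(OC)c(OC)c2o1
F4 | step 3 | 2-(benzyloxy)-6-methoxybenzoic acid | COc1cccc(OCc2ccccc2)c1C(=O)O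
F5 | step 3 | 2-(benzyloxy)-6-methoxybenzoyl chloride | COc1cccc(OCc2ccccc2)c1C(=O)Cl
F6 | step 3 | 1-[2-(benzyloxy)-6-methoxyphenyl]-3-(2-hydroxy-3,4,6-trimethoxyphenyl)propane-1,3-dione | COc1cccc(OCc2ccccc2)c1C(=O)CC(=O)c1c(OC)cc(OC)c(OC)c1O
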